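The isoflavone is opened at the C4–C4a bond of ring C, which leads back to a 2-aryl-3-aryloxyacrylic acid. Ring A is a phloroglucinol unit: the two carbons ortho to O1 are symmetry-related, as C5 and C7 carry identical oxygen groups, so acylation at either one creates the same C4a and only one chromone. In one operation the acid is turned into its chloride and closed onto ring A by a buffered SnCl4 Friedel–Crafts acylation that forms C4–C4a and the pyranone. The precursor is the Z acid bearing the O-allyl, C-prenyl guaiacyl ring B on the future C3 and a 3,5-bis(allyloxy)phenoxy group on the future C2; zerovalent palladium then frees the three phenols.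

Key step: step 10

Assumption: methyl homovanillate (4) is taken as a catalogue compound; otherwise it is one Fischer esterification away from homovanillic acid.

Remarks on the design:
- "Prenyl" means 3-methylbut-2-en-1-yl. In 11 and 13–16, Z means that the ester (acid, acid chloride) group and the oxygen substituent on the alkene are cis, the arrangement needed for ring closure.
- The prenyl chain is built by cross-metathesis on the free phenol 6, before any O-allyl group is present, so the allyl ethers never meet the ruthenium carbene.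
- The Z geometry is set by a chelation-controlled enol tosylation and carried through a stereoretentive vinylic substitution.

Step 1
Reactants: 1 phloroglucinol; 2 allyl bromide
Product: 3 3,5-bis(allyloxy)phenol
Conditions: allyl bromide (2 equiv), K2CO3, DMF, 0 °C to rt; chromatography
Reagents that add atoms: allyl bromide (2), C=CCBr
Why: Williamson etherification of a threefold-symmetric triphenol is statistical, so two equivalents of halide in a dipolar aprotic solvent (which favours O- over C-alkylation) should give the diether as the main fraction, separable from mono- and triether.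

Step 2
Reactants: 4 methyl homovanillate; 2 allyl bromide
Product: 5 methyl 2-[4-(allyloxy)-3-methoxyphenyl]acetate
Conditions: allyl bromide, K2CO3, acetone, reflux
Reagents that add atoms: allyl bromide (2), C=CCBr
Why: Williamson etherification at the only acidic OH; the methyl ester is inert to K2CO3 in acetone.

Step 3
Reactants: 5 methyl 2-[4-(allyloxy)-3-methoxyphenyl]acetate
Product: 6 methyl 2-(3-allyl-4-hydroxy-5-methoxyphenyl)acetate
Conditions: N,N-diethylaniline, 200 °C
Reagents that add atoms: none
Why: Aromatic Claisen rearrangement ([3,3]-sigmatropic shift, then tautomerisation) delivers the allyl group to the only ortho carbon that bears hydrogen, since the other ortho carbon carries the methoxy group and the para carbon carries the acetate chain.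

Step 4
Reactants: 6 methyl 2-(3-allyl-4-hydroxy-5-methoxyphenyl)acetate; 7 2-methyl-2-butene
Product: 8 methyl 2-[4-hydroxy-3-methoxy-5-(3-methylbut-2-en-1-yl)phenyl]acetate
Conditions: second-generation Grubbs catalyst (5 mol%), 2-methyl-2-butene/CH2Cl2, 40 °C, sealed vessel
Reagents that add atoms: 2-methyl-2-butene (7), CC=C(C)C
Why: Olefin cross-metathesis of the terminal allylarene with an excess of the trisubstituted alkene transfers the isopropylidene end and releases propene, and the ruthenium carbene tolerates the free phenol and the ester.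

Step 5
Reactants: 8 methyl 2-[4-hydroxy-3-methoxy-5-(3-methylbut-2-en-1-yl)phenyl]acetate; 2 allyl bromide
Product: 9 methyl 2-[4-(allyloxy)-3-methoxy-5-(3-methylbut-2-en-1-yl)phenyl]acetate
Conditions: allyl bromide, K2CO3, DMF, 50 °C
Reagents that add atoms: allyl bromide (2), C=CCBr
Why: Williamson etherification of the flanked phenol, which needs the more polar solvent and gentle warming; base leaves the prenyl chain and the ester untouched.

Step 6
Reactants: 9 methyl 2-[4-(allyloxy)-3-methoxy-5-(3-methylbut-2-en-1-yl)phenyl]acetate; 10 methyl formate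
Product: 11 methyl (Z)-2-[4-(allyloxy)-3-methoxy-5-prenylphenyl]-3-hydroxyacrylate (the enol form of the α-formyl ester)
Conditions: NaH, HCO2Me, THF, 0 °C to rt; then 1 M HCl, 0 °C
Reagents that add atoms: methyl formate (10), COC=O
Why: Crossed Claisen condensation (C-formylation of the arylacetate enolate) is pulled to completion by deprotonation of the product, which after neutralisation should sit as the hydrogen-bonded Z enol.

Step 7
Reactants: 11 methyl (Z)-2-[4-(allyloxy)-3-methoxy-5-prenylphenyl]-3-hydroxyacrylate; 12 p-toluenesulfonyl chloride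
Product: 13 methyl (Z)-2-[4-(allyloxy)-3-methoxy-5-prenylphenyl]-3-(tosyloxy)acrylate
Conditions: TsCl, TMEDA, LiCl, MeCN, 0 °C
Reagents that add atoms: p-toluenesulfonyl chloride (12), Cc1ccc(cc1)S(=O)(=O)Cl
Why: O-Sulfonylation of the enolate, in which lithium bridges the enolate oxygen and the ester carbonyl, so the tosyloxy group is fixed cis to the ester (Z).

Step 8
Reactants: 13 methyl (Z)-2-[4-(allyloxy)-3-methoxy-5-prenylphenyl]-3-(tosyloxy)acrylate; 3 3,5-bis(allyloxy)phenol
Product: 14 methyl (Z)-2-[4-(allyloxy)-3-methoxy-5-prenylphenyl]-3-[3,5-bis(allyloxy)phenoxy]acrylate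
Conditions: K2CO3, DMF, rt
Reagents that add atoms: none
Why: Nucleophilic vinylic substitution by addition–elimination: the phenoxide adds to C3 of the acceptor alkene and the resulting ester enolate expels tosylate, a sequence that with a good leaving group should run with net retention and keep the aryloxy group cis to the ester.

Step 9
Reactants: 14 methyl (Z)-2-[4-(allyloxy)-3-methoxy-5-prenylphenyl]-3-[3,5-bis(allyloxy)phenoxy]acrylate
Product: 15 (Z)-2-[4-(allyloxy)-3-methoxy-5-prenylphenyl]-3-[3,5-bis(allyloxy)phenoxy]acrylic acid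
Conditions: LiOH, THF/H2O, rt to 40 °C; then 1 M HCl to pH 3, 0 °C
Reagents that add atoms: lithium hydroxide, [Li+].[OH-]
Why: Saponification (acyl substitution by hydroxide) should outrun attack at the donor-substituted C3, as it does for β-alkoxyacrylates, and leaving out methanol excludes exchange of the aryloxy group by methoxide; allyl ethers and the prenyl chain are inert to base.

Step 10
Reactants: 15 (Z)-2-[4-(allyloxy)-3-methoxy-5-prenylphenyl]-3-[3,5-bis(allyloxy)phenoxy]acrylic acid
Product: 17 5,7-bis(allyloxy)-3-[4-(allyloxy)-3-methoxy-5-prenylphenyl]chromen-4-one, via acid chloride 16 (not isolated)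
Conditions: 1-chloro-N,N,2-trimethylprop-1-enylamine (1.1 equiv), CH2Cl2, 0 °C to rt; then 2,6-di-tert-butyl-4-methylpyridine, SnCl4, CH2Cl2, −78 to −40 °C
Reagents that add atoms: none
Why: The chloroenamine converts the acid into acid chloride 16 under neutral conditions with only a neutral amide as by-product; SnCl4 then polarises or ionises the C–Cl bond, the acyl carbon (stabilised by the 3-aryloxy donor) attacks the ring A carbon that is ortho to the ether oxygen, ortho to one allyloxy group and para to the other, and the hindered pyridine takes the proton from the arenium ion. The closest known reaction type is the Friedel–Crafts cyclodehydration of 3-aryloxyacrylic acids to chromones. Ring C closes in a 6-exo-trig mode at the acyl carbon (C=O outside the new ring), with the attacking arene C=C inside the ring. No stereocentre is formed. The step needs a single site on ring A and survival of the prenyl alkene and the allyl ethers: the first follows because the two carbons ortho to O1 are exchanged by the local symmetry of the 3,5-bis(allyloxy)phenoxy ring and the para carbon cannot reach the acyl group, the second from working at −78 to −40 °C with a proton scavenger too hindered to bind SnCl4. The Z geometry holds the acyl group next to the aryloxy ring, and any E isomer carried along should still converge, because the donor–acceptor acylium ion has a low barrier to rotation about the former C=C bond.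

Step 11
Reactants: 17 5,7-bis(allyloxy)-3-[4-(allyloxy)-3-methoxy-5-prenylphenyl]chromen-4-one
Product: 18 2'-deoxypiscerythrone (5,7-dihydroxy-3-[4-hydroxy-3-methoxy-5-(3-methylbut-2-en-1-yl)phenyl]chromen-4-one)
Conditions: Pd(PPh3)4 (5–10 mol%), morpholine, THF, rt
Reagents that add atoms: none
Why: Zerovalent palladium ionises each aryl allyl ether to a π-allyl complex and a phenoxide and morpholine takes up the allyl group (Tsuji–Trost-type allyl transfer), while the C-prenyl chain and the methyl ether offer no leaving group and stay.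

Compound list
1 | phloroglucinol (benzene-1,3,5-triol) | Oc1cc(O)cc(O)c1 | starting material
2 | allyl bromide | C=CCBr | starting material
3 | 3,5-bis(allyloxy)phenol | Oc1cc(OCC=C)cc(OCC=C)c1 | intermediate
4 | methyl homovanillate (methyl 2-(4-hydroxy-3-methoxyphenyl)acetate) | COC(=O)Cc1ccc(O)c(OC)c1 | starting material
5 | methyl 2-[4-(allyloxy)-3-methoxyphenyl]acetate | COC(=O)Cc1ccc(OCC=C)c(OC)c1 | intermediate
6 | methyl 2-(3-allyl-4-hydroxy-5-methoxyphenyl)acetate | COC(=O)Cc1cc(CC=C)c(O)c(OC)c1 | intermediate
7 | 2-methyl-2-butene | CC=C(C)C | starting material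
8 | methyl 2-[4-hydroxy-3-methoxy-5-(3-methylbut-2-en-1-yl)phenyl]acetate | COC(=O)Cc1cc(CC=C(C)C)c(O)c(OC)c1 | intermediate
9 | methyl 2-[4-(allyloxy)-3-methoxy-5-(3-methylbut-2-en-1-yl)phenyl]acetate | COC(=O)Cc1cc(CC=C(C)C)c(OCC=C)c(OC)c1 | intermediate
10 | methyl formate | COC=O | starting material
11 | methyl (Z)-2-[4-(allyloxy)-3-methoxy-5-prenylphenyl]-3-hydroxyacrylate | COC(=O)/C(=C\O)c1cc(OC)c(OCC=C)c(CC=C(C)C)c1 | intermediate
12 | p-toluenesulfonyl chloride | Cc1ccc(cc1)S(=O)(=O)Cl | starting material
13 | methyl (Z)-2-[4-(allyloxy)-3-methoxy-5-prenylphenyl]-3-(tosyloxy)acrylate | COC(=O)/C(=C\OS(=O)(=O)c1ccc(C)cc1)c1cc(OC)c(OCC=C)c(CC=C(C)C)c1 | intermediate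
14 | methyl (Z)-2-[4-(allyloxy)-3-methoxy-5-prenylphenyl]-3-[3,5-bis(allyloxy)phenoxy]acrylate | COC(=O)/C(=C\Oc1cc(OCC=C)cc(OCC=C)c1)c1cc(OC)c(OCC=C)c(CC=C(C)C)c1 | intermediate
15 | (Z)-2-[4-(allyloxy)-3-methoxy-5-prenylphenyl]-3-[3,5-bis(allyloxy)phenoxy]acrylic acid | OC(=O)/C(=C\Oc1cc(OCC=C)cc(OCC=C)c1)c1cc(OC)c(OCC=C)c(CC=C(C)C)c1 | intermediate
16 | (Z)-2-[4-(allyloxy)-3-methoxy-5-prenylphenyl]-3-[3,5-bis(allyloxy)phenoxy]acryloyl chloride | ClC(=O)/C(=C\Oc1cc(OCC=C)cc(OCC=C)c1)c1cc(OC)c(OCC=C)c(CC=C(C)C)c1 | intermediate
17 | 5,7-bis(allyloxy)-3-[4-(allyloxy)-3-methoxy-5-prenylphenyl]chromen-4-one | C=CCOc1cc(OCC=C)c2c(c1)occ(-c1cc(OC)c(OCC=C)c(CC=C(C)C)c1)c2=O | intermediate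
18 | 2'-deoxypiscerythrone | COc1cc(-c2coc3cc(O)cc(O)c3c2=O)cc(CC=C(C)C)c1O | target

Total step count: 11. Longest linear sequence: 10 steps (steps 2 to 11, from 4 to 18); step 1 supplies 3 for step 8.

Steps most likely to fail

Step 10. The prenyl double bond may be protonated or take up chloride, or enter cation–olefin side reactions, before the ring has closed. The Lewis acid may also strip or shift an allyl ether. The fallback postpones the prenyl group until after ring closure, so that only monosubstituted alkenes meet the Lewis acid. It sets out from 6 and comes back at 18: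
- O-allylation of 6 (2, K2CO3, DMF) should give methyl 2-[3-allyl-4-(allyloxy)-5-methoxyphenyl]acetate F1.
- Formylation (10, NaH, THF) should give methyl (Z)-2-[3-allyl-4-(allyloxy)-5-methoxyphenyl]-3-hydroxyacrylate F2.
- Tosylation (12, TMEDA, LiCl) should give methyl (Z)-2-[3-allyl-4-(allyloxy)-5-methoxyphenyl]-3-(tosyloxy)acrylate F3.
- Displacement by 3 (K2CO3, DMF) should give methyl (Z)-2-[3-allyl-4-(allyloxy)-5-methoxyphenyl]-3-[3,5-bis(allyloxy)phenoxy]acrylate F4.
- LiOH in THF/H2O should give (Z)-2-[3-allyl-4-(allyloxy)-5-methoxyphenyl]-3-[3,5-bis(allyloxy)phenoxy]acrylic acid F5.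
- The chloroenamine should give (Z)-2-[3-allyl-4-(allyloxy)-5-methoxyphenyl]-3-[3,5-bis(allyloxy)phenoxy]acryloyl chloride F6, which is not isolated.
- SnCl4, which may now be used warmer, should close F6 to 5,7-bis(allyloxy)-3-[3-allyl-4-(allyloxy)-5-methoxyphenyl]chromen-4-one F7.
- Pd(PPh3)4 with morpholine should remove the three O-allyl groups and leave the C-allyl group, giving 3-(3-allyl-4-hydroxy-5-methoxyphenyl)-5,7-dihydroxychromen-4-one F8.
- Cross-metathesis of F8 with 7 (second-generation Grubbs catalyst) should then build the prenyl chain and rejoin the route at 18.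

Step 8. The phenoxide may attack sulfur instead of C3, which transfers the sulfonyl group and returns the enolate of 11, or the carbanion intermediate may live long enough to scramble the alkene geometry. The fallback replaces the sulfonate by a vinyl halide, whose only electrophilic site is carbon. It sets out from 11: Vilsmeier-type chlorination of the enol (oxalyl chloride, catalytic DMF, 2,6-lutidine, CH2Cl2, 0 °C) should give methyl (Z)-3-chloro-2-[4-(allyloxy)-3-methoxy-5-prenylphenyl]acrylate F9. Addition–elimination of 3 on F9 (K2CO3, DMF, with DABCO as nucleophilic catalyst if needed) comes back at 14. Either geometry of F9 serves, since step 10 tolerates both isomers of the acid.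

Step 9. Hydroxide may add to C3 and expel the aryloxide, which undoes step 8, or the hindered, donor-conjugated ester may hydrolyse too slowly. The fallback changes the bond that is broken. It sets out from 14 and uses LiI in refluxing EtOAc, where iodide attacks the methyl carbon (SN2 O-dealkylation) and never approaches C3; the lithium carboxylate gives 15 on mild acidification. This fallback makes no new compound (F0) and comes back at 15.

Further compounds
F1 | step 10 | methyl 2-[3-allyl-4-(allyloxy)-5-methoxyphenyl]acetate | COC(=O)Cc1cc(CC=C)c(OCC=C)c(OC)c1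
F2 | step 10 | methyl (Z)-2-[3-allyl-4-(allyloxy)-5-methoxyphenyl]-3-hydroxyacrylate | COC(=O)/C(=C\O)c1cc(OC)c(OCC=C)c(CC=C)c1
F3 | step 10 | methyl (Z)-2-[3-allyl-4-(allyloxy)-5-methoxyphenyl]-3-(tosyloxy)acrylate | COC(=O)/C(=C\OS(=O)(=O)c1ccc(C)cc1)c1cc(OC)c(OCC=C)c(CC=C)c1
F4 | step 10 | methyl (Z)-2-[3-allyl-4-(allyloxy)-5-methoxyphenyl]-3-[3,5-bis(allyloxy)phenoxy]acrylate | COC(=O)/C(=C\Oc1cc(OCC=C)cc(OCC=C)c1)c1cc(OC)c(OCC=C)c(CC=C)c1
F5 | step 10 | (Z)-2-[3-allyl-4-(allyloxy)-5-methoxyphenyl]-3-[3,5-bis(allyloxy)phenoxy]acrylic acid | OC(=O)/C(=C\Oc1cc(OCC=C)cc(OCC=C)c1)c1cc(OC)c(OCC=C)c(CC=C)c1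
F6 | step 10 | (Z)-2-[3-allyl-4-(allyloxy)-5-methoxyphenyl]-3-[3,5-bis(allyloxy)phenoxy]acryloyl chloride | ClC(=O)/C(=C\Oc1cc(OCC=C)cc(OCC=C)c1)c1cc(OC)c(OCC=C)c(CC=C)c1
F7 | step 10 | 5,7-bis(allyloxy)-3-[3-allyl-4-(allyloxy)-5-methoxyphenyl]chromen-4-one | C=CCOc1cc(OCC=C)c2c(c1)occ(-c1cc(OC)c(OCC=C)c(CC=C)c1)c2=O
F8 | step 10 | 3-(3-allyl-4-hydroxy-5-methoxyphenyl)-5,7-dihydroxychromen-4-one | COc1cc(-c2coc3cc(O)cc(O)c3c2=O)cc(CC=C)c1O
F9 | step 8 | methyl (Z)-3-chloro-2-[4-(allyloxy)-3-methoxy-5-prenylphenyl]acrylate | COC(=O)/C(=C\Cl)c1cc(OC)c(OCC=C)c(CC=C(C)C)c1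
F0 | step 9 | none | none
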